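[Partner] stands in no column of the earlier runs, so I cannot get a rate constant for either substrate out of them.

| flask | left-handed substrate | right-handed substrate | solid reagent | free catalyst | impurity | remark | time |
|---|---|---|---|---|---|---|---|
| epsilon | 0.10 M | 0.10 M | 0.15 M | 0.67 mM | 0.12 mM | run made earlier |  |
| eta | 0.10 M | 0.10 M | 0.15 M | 1.5 mM | 0.12 mM | run made earlier |  |
| flask | 0.10 M | 0.10 M | 0.150 M | 1.0 mM | 0.12 mM |  | 2.0 min |

- epsilon (time / s: right-handed substrate / %, left-handed substrate / %): 10.0: 49.9, 25.9; 12.0: 50.5, 20.1; 20.0: 49.2, 9.9; 30.0: 48.1, 2.6; 50.0: 48.8, 0; 80.0: 46.6, 0
- eta (time / s: right-handed substrate / %, left-handed substrate / %): 10.0: 49.4, 15.4; 12.0: 49.8, 10.3; 20.0: 49.5, 0.5; 30.0: 47.8, 0; 40.0: 46.9, 0; 60.0: 44.5, 0.2; 80.0: 41.9, 0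

(each reading ± 0.5 percentage points)

- free catalyst is single-handed; left-handed substrate and right-handed substrate are mirror images of each other, charged as a racemate, each of them at the stated concentration
- solid reagent is a solid; its amount is given per volume of the solution
- on the list of suspects stand: partner + free catalyst + left-handed substrate -> free catalyst + left-handed product; partner + free catalyst + right-handed substrate -> free catalyst + right-handed product; left-handed product <-> right-handed product; solid reagent <-> partner; free catalyst + impurity -> spent catalyst
- at the start none of the solid reagent is in solution

* whether the excess of right-handed substrate over left-handed substrate among what is left of the two reaches 80% by 2.0 min (yes / no)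
* the highest excess of right-handed substrate over left-handed substrate among what is left of the two up to 2.0 min

1. A ratio is within reach. On the suspected steps, both substrates in a flask meet the same [partner] and [free catalyst] at any moment. These cancel in the selectivity factor s, the fractional loss rate of left-handed substrate over that of right-handed substrate.

2. First way, from the epsilon run: integrated, s is the logarithm of the fraction of left-handed substrate left over that of right-handed substrate left. At 30.0 s it reads 76.3. But the right-handed loss is 1.9 percentage points against a scatter of 0.5 points, so this reading is soft.

3. Second way, from the eta run: left-handed substrate falls at 0.201 s⁻¹ between 10.0 s and 12.0 s, and right-handed substrate at 0.00263 s⁻¹ between 30.0 s and 80.0 s. Their ratio reads 76.4. This way compares two moments, so a rise of [partner] between them would make it read low. So the closeness of the two figures is no check: the first is soft and the second reads low. I carry s as a floor, of about this size or higher.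

4. An excess of 80% means left-handed substrate stands at (1 − excess)/(1 + excess) of right-handed substrate. With s at its floor, right-handed substrate then still holds 48.6% of the two charged together, and a higher s leaves more. At the same floor, the forecast's top comes with 45.3% left, and again a higher s leaves more.

5. The flask has 0.880 mM of catalyst beyond the impurity, more than the epsilon run's 0.550 mM, and that run read an excess of 89.7% at 30.0 s. The flask's 2.0 min is far longer, so I say yes.

6. The forecast answers yes, with a top of 99.9%: “The selectivity is therefore very high.”

7. The flask gives yes, with a top of 100%.

    partner + free catalyst + left-handed substrate → free catalyst + left-handed product (k = 10900 M⁻² s⁻¹)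
    partner + free catalyst + right-handed substrate → free catalyst + right-handed product (k = 71.2 M⁻² s⁻¹)
    left-handed product ⇌ right-handed product (k = 0.155 s⁻¹)
    solid reagent ⇌ partner, rate k4*(cs4 - [partner]) while solid is left; crystals form when [partner] > cs4 (solubility = 24.0 mM, k = 0.520 s⁻¹)
    free catalyst + impurity → spent catalyst (k = 8170 M⁻¹ s⁻¹)

8. In the flask the excess reaches 80% at 0.306 min, with 49.3% of right-handed substrate left, above the 48.6% that s at its floor of 76.3 gave. Carried to the run at twice the dilution, the floor puts an excess of 99.9% at 45.3% of right-handed substrate left or more, and that run ends at an excess of >99.9%.

(The data are calculated with made-up constants; the scatter is artificial.)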